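The route rests on disconnecting the 8-O-4' unit: the ether bond from C8 to the oxygen on C4' of the 2,6-dimethoxylated ring B, and the benzylic C7–OH bond next to it. The two methoxy groups flanking that oxygen allow the ring B radical to bond only through oxygen. One oxidative operation joins C8 of an isoeugenol radical to the phenoxyl oxygen of syringaldehyde and lets water add to C7 of the resulting ring A quinone methide. This builds both skeletal C–O bonds and the erythro C7/C8 relationship without closing a ring. The precursors are the two unprotected commercial phenols. Methylation, resolution through (1S)-camphanate diastereomers, Horner–Wadsworth–Emmons olefination and one global i-Bu2AlH reduction complete the single enantiomer.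

Key step: step 1

Remark: neolignan numbering is used (ring A with chain C7, C8, C9; ring B primed; C7 = C1 and C8 = C2 of the propane names); the target is the erythro (7R,8S) isomer, and because the coupling cannot control absolute configuration, the racemate is resolved afterwards.

Step 1
Reactants: 1 (E)-isoeugenol; 2 syringaldehyde
Product: 4 erythro-4-{[1-hydroxy-1-(4-hydroxy-3-methoxyphenyl)propan-2-yl]oxy}-3,5-dimethoxybenzaldehyde (racemate), via quinone methide 3 (not isolated)
Conditions: Ag2O (1.5 equiv), 2 (3 equiv), acetone/H2O (9:1), rt, dark; 1 added over 6 h by syringe pump; filtration through Celite, aq. NaHCO3 wash (removes excess 2), chromatography (threo isomer and isoeugenol dimers removed)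
Reagents that add atoms: water, O
Why: Oxidative phenol cross-coupling followed by quinone methide hydration: monovalent silver on the Ag2O surface takes one electron and one proton from each phenol; the phenoxyl radical of 2, blocked at both ortho carbons by methoxy groups and at the para carbon by the formyl group, is long-lived and can bond productively only through oxygen, whereas the radical of 1 is transient and carries high spin density on C8, so their combination forms the C8–O bond and leaves ring A as quinone methide 3. Water then adds to the electrophilic C7 of 3 in a 1,6-conjugate addition that restores the aromatic ring A and forms the C7–O bond. No ring is closed. Both stereocentres arise here: C8 is formed without facial bias in the radical combination, hence the racemate, and C7 is set relative to C8 by substrate control, because in the conformer of 3 that minimises allylic 1,3-strain (C8–H eclipsing the exocyclic C=C) water should attack the face anti to the bulky, electronegative 2,6-dimethoxyaryloxy group, which leads to the erythro isomer. The selectivity the step needs is cross-coupling over homo-coupling of 1, secured by the persistent radical effect: 2 is in threefold excess and 1 is kept at low stationary concentration by slow addition, while the large molar excess of water should outcompete phenol addition to 3. The closest known reaction type is the dehydrogenative 8-O-4' coupling of propenylphenols with 2,6-dimethoxyphenols by Ag2O or oxidase enzymes in wet solvents.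

Step 2
Reactants: 4 erythro-4-{[1-hydroxy-1-(4-hydroxy-3-methoxyphenyl)propan-2-yl]oxy}-3,5-dimethoxybenzaldehyde (racemate)
Product: 5 erythro-4-{[1-(3,4-dimethoxyphenyl)-1-hydroxypropan-2-yl]oxy}-3,5-dimethoxybenzaldehyde (racemate)
Conditions: MeI, K2CO3, acetone, rt
Reagents that add atoms: iodomethane, CI
Why: Williamson ether synthesis in which K2CO3 deprotonates only the ring A phenol (far more acidic than the C7 alcohol) and the phenoxide attacks MeI by SN2 at a temperature too low for base-induced quinone methide formation, so C7, C8 and the aldehyde should remain untouched.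

Step 3
Reactants: 5 erythro-4-{[1-(3,4-dimethoxyphenyl)-1-hydroxypropan-2-yl]oxy}-3,5-dimethoxybenzaldehyde (racemate)
Product: 6 (1R,2S)-1-(3,4-dimethoxyphenyl)-2-(4-formyl-2,6-dimethoxyphenoxy)propyl (1S,4R)-camphanate (single diastereomer)
Conditions: (1S)-(−)-camphanic chloride, Et3N, 4-(dimethylamino)pyridine (cat.), CH2Cl2, 0 °C to rt; then separation of the two diastereomeric esters by chromatography on silica gel and crystallisation
Reagents that add atoms: (1S)-(−)-camphanic chloride, ClC(=O)[C@@]12CC[C@@](C)(C(=O)O1)C2(C)C
Why: Classical resolution through covalent diastereomers by nucleophile-catalysed esterification, in which no stereocentre is made or broken, the acid chloride has no α-hydrogen and so cannot racemise, and the camphanoyl group serves both as an internal reference of known configuration for assigning the (1R,2S) ester by X-ray crystallography and as protection of the C7 hydroxyl in the next step.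

Step 4
Reactants: 6 (1R,2S)-1-(3,4-dimethoxyphenyl)-2-(4-formyl-2,6-dimethoxyphenoxy)propyl (1S,4R)-camphanate; 7 triethyl phosphonoacetate
Product: 8 ethyl (E)-3-[4-({(1R,2S)-1-[(1S,4R)-camphanoyloxy]-1-(3,4-dimethoxyphenyl)propan-2-yl}oxy)-3,5-dimethoxyphenyl]prop-2-enoate
Conditions: 7 (1.3 equiv), NaH (1.2 equiv), THF, 0 °C; then 6, 0 °C to rt
Reagents that add atoms: none
Why: Horner–Wadsworth–Emmons olefination in which the preformed sodium salt of the stabilised phosphonate adds reversibly to the unhindered aryl aldehyde and eliminates to the (E)-cinnamate, while this weakly nucleophilic carbanion should leave the hindered camphanate and its lactone alone and neither stereocentre bears an acidic hydrogen.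

Step 5
Reactants: 8 ethyl (E)-3-[4-({(1R,2S)-1-[(1S,4R)-camphanoyloxy]-1-(3,4-dimethoxyphenyl)propan-2-yl}oxy)-3,5-dimethoxyphenyl]prop-2-enoate
Product: 9 (1R,2S)-1-(3,4-dimethoxyphenyl)-2-{4-[(E)-3-hydroxyprop-1-en-1-yl]-2,6-dimethoxyphenoxy}propan-1-ol
Conditions: i-Bu2AlH (DIBAL-H, 8 equiv), CH2Cl2, −78 to 0 °C; aq. KNaC4H4O6 (Rochelle salt) work-up
Reagents that add atoms: none
Why: Hydride reduction of esters with i-Bu2AlH, which should convert the conjugated ethyl ester by 1,2-addition into the (E)-allylic alcohol without touching the C=C bond and, in the same operation, cleave the camphanate at its acyl carbon so that the C7 hydroxyl is freed with retention, the C7–O bond never being broken.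

Compound list
1 | (E)-isoeugenol, 2-methoxy-4-[(E)-prop-1-en-1-yl]phenol | COc1cc(/C=C/C)ccc1O | starting material
2 | syringaldehyde, 4-hydroxy-3,5-dimethoxybenzaldehyde | COc1cc(C=O)cc(OC)c1O | starting material
3 | ring A quinone methide, 4-{[1-(3-methoxy-4-oxocyclohexa-2,5-dien-1-ylidene)propan-2-yl]oxy}-3,5-dimethoxybenzaldehyde (racemic at C8, one enantiomer drawn; geometry of the exocyclic C=C not defined) | COC1=CC(=C[C@H](C)Oc2c(OC)cc(C=O)cc2OC)C=CC1=O | intermediate (not isolated)
4 | erythro-4-{[1-hydroxy-1-(4-hydroxy-3-methoxyphenyl)propan-2-yl]oxy}-3,5-dimethoxybenzaldehyde (racemate; (1R,2S) enantiomer drawn) | COc1cc([C@@H](O)[C@H](C)Oc2c(OC)cc(C=O)cc2OC)ccc1O | intermediate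
5 | erythro-4-{[1-(3,4-dimethoxyphenyl)-1-hydroxypropan-2-yl]oxy}-3,5-dimethoxybenzaldehyde (racemate; (1R,2S) enantiomer drawn) | COc1ccc([C@@H](O)[C@H](C)Oc2c(OC)cc(C=O)cc2OC)cc1OC | intermediate
6 | (1R,2S)-1-(3,4-dimethoxyphenyl)-2-(4-formyl-2,6-dimethoxyphenoxy)propyl (1S,4R)-4,7,7-trimethyl-3-oxo-2-oxabicyclo[2.2.1]heptane-1-carboxylate | COc1ccc([C@@H](OC(=O)[C@@]23CC[C@@](C)(C(=O)O2)C3(C)C)[C@H](C)Oc2c(OC)cc(C=O)cc2OC)cc1OC | intermediate
7 | triethyl phosphonoacetate | CCOC(=O)CP(=O)(OCC)OCC | starting material
8 | ethyl (E)-3-[4-({(1R,2S)-1-[(1S,4R)-camphanoyloxy]-1-(3,4-dimethoxyphenyl)propan-2-yl}oxy)-3,5-dimethoxyphenyl]prop-2-enoate | COc1ccc([C@@H](OC(=O)[C@@]23CC[C@@](C)(C(=O)O2)C3(C)C)[C@H](C)Oc2c(OC)cc(/C=C/C(=O)OCC)cc2OC)cc1OC | intermediate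
9 | (1R,2S)-1-(3,4-dimethoxyphenyl)-2-{4-[(E)-3-hydroxyprop-1-en-1-yl]-2,6-dimethoxyphenoxy}propan-1-ol, the (7R,8S) erythro neolignan | COc1ccc([C@@H](O)[C@H](C)Oc2c(OC)cc(/C=C/CO)cc2OC)cc1OC | target

Total step count: 5. Longest linear sequence: 5 steps (1 and 2 to 9).

Steps most likely to fail

Step 1. What may go wrong: homo-coupling of the isoeugenol radical (8-5' and 8-O-4' dimers) may outpace cross-coupling; the quinone methide may be hydrated with little erythro preference or be trapped by excess 2; the formyl group may be over-oxidised on the silver surface. Fallback (ionic construction of the same ether and carbinol): setting out from 2, O-alkylation with commercial 2-bromo-1-(3,4-dimethoxyphenyl)propan-1-one (CC(Br)C(=O)c1ccc(OC)c(OC)c1; K2CO3, DMF, rt) should give the racemic keto ether aldehyde F1. Horner–Wadsworth–Emmons olefination of its aldehyde with 7 (NaH, THF, 0 °C) should give the keto cinnamate F2. Chelation-controlled reduction of the ketone with Zn(BH4)2 (Et2O, 0 °C), hydride arriving on the face of the chelate that carries C8–H, should give mainly the racemic erythro hydroxy ester F3. Acylation of F3 with (1S)-camphanic chloride and separation of the diastereomers under the conditions of step 3 comes back to the route at 8.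

Step 3. What may go wrong: the two camphanates may differ too little in mobility and solubility to be separated. Fallback (catalytic kinetic resolution in place of separating stoichiometric diastereomers): setting out from 5, enantioselective acylation with isobutyric anhydride and the chiral isothiourea 2-phenyl-2,3-dihydroimidazo[2,1-b]benzothiazole (benzotetramisole) is run past half conversion (i-Pr2NEt, CHCl3, 0 °C). The antipode of the catalyst that acylates the (1S,2R)-alcohol faster is chosen in a trial run with each enantiomer. This should leave the (1R,2S)-alcohol F4, which is separated from the isobutyrate of its enantiomer by chromatography. Acylation of F4 with (1S)-camphanic chloride under the conditions of step 3 comes back to the route at 6, where one recrystallisation should remove any residual minor diastereomer.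

Step 5. What may go wrong: hydride attack on the hindered camphanate carbonyl may be slow or incomplete and its lactone only partly reduced, giving mixtures of polar products that are hard to separate from the diol. Fallback (solvolytic removal of the acyl group before the reduction): setting out from 8, methanolysis (K2CO3, MeOH, rt) should cleave the camphanate and transesterify the ethyl ester, giving the hydroxy methyl cinnamate F5; any ethyl ester that survives is reduced to the same product. i-Bu2AlH (3 equiv, CH2Cl2, −78 °C) then has only one ester to reduce and comes back to the route at 9.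

Further compounds
F1 | step 1 | 4-{[1-(3,4-dimethoxyphenyl)-1-oxopropan-2-yl]oxy}-3,5-dimethoxybenzaldehyde (racemate) | COc1ccc(C(=O)C(C)Oc2c(OC)cc(C=O)cc2OC)cc1OC
F2 | step 1 | ethyl (E)-3-(4-{[1-(3,4-dimethoxyphenyl)-1-oxopropan-2-yl]oxy}-3,5-dimethoxyphenyl)prop-2-enoate (racemate) | COc1ccc(C(=O)C(C)Oc2c(OC)cc(/C=C/C(=O)OCC)cc2OC)cc1OC
F3 | step 1 | ethyl (E)-3-(4-{[erythro-1-(3,4-dimethoxyphenyl)-1-hydroxypropan-2-yl]oxy}-3,5-dimethoxyphenyl)prop-2-enoate (racemate; (1R,2S) enantiomer drawn) | COc1ccc([C@@H](O)[C@H](C)Oc2c(OC)cc(/C=C/C(=O)OCC)cc2OC)cc1OC
F4 | step 3 | 4-{[(1R,2S)-1-(3,4-dimethoxyphenyl)-1-hydroxypropan-2-yl]oxy}-3,5-dimethoxybenzaldehyde (single enantiomer of 5) | COc1ccc([C@@H](O)[C@H](C)Oc2c(OC)cc(C=O)cc2OC)cc1OC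
F5 | step 5 | methyl (E)-3-(4-{[(1R,2S)-1-(3,4-dimethoxyphenyl)-1-hydroxypropan-2-yl]oxy}-3,5-dimethoxyphenyl)prop-2-enoate | COc1ccc([C@@H](O)[C@H](C)Oc2c(OC)cc(/C=C/C(=O)OC)cc2OC)cc1OC
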